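**Plan**

- The last cut frees the C5 hydroxyl from a benzyl ether. Before that, the flavonol oxidation pattern of ring C (C3–OH, C4=O, C2=C3) is traced back to the C3=C4 alkene of a 2-aryl-2H-chromene.
- The chromene is cut at O1–C2 and C4–C4a into 5-(benzyloxy)-2,3-dimethoxyphenol (ring A with O1) and (E)-3,4,5-trimethoxycinnamaldehyde (ring B with C2, C3, C4).
- Enabling feature: O1 sits on C8a, and its ortho neighbour C8 carries a methoxy group. C4a is therefore the only free ortho carbon, activated by the oxygens on C5, C7 and C8a, so the annulation can only give the 5,7,8-oxygenated ring A/ring C pattern.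
- Forward: the ring A phenol is made in three steps and the enal in one. Ring C is the only ring formed (step 5), then dihydroxylated, oxidized twice with tautomerization, and debenzylated.
- Stereochemistry: the target is achiral. C2 arises racemic in step 5, C3 and C4 are set relative to it in step 6 (anti to the C2 aryl), and all three are erased in step 7.

Key step: step 5

Remark: the C5 oxygen is carried as a benzyl ether so that the final unmasking is a hydrogenolysis and not a selective cleavage of one methyl ether among six. All chiral intermediates are racemic, with one enantiomer drawn. Compounds 1 and 6, (triphenylphosphoranylidene)acetaldehyde and phenylboronic acid are taken as commercial.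

**Route**

Step 1
Reactants: 1 3-bromo-4,5-dimethoxybenzaldehyde
Product: 3 3-bromo-4,5-dimethoxyphenol, via aryl formate 2 (not isolated)
Conditions: mCPBA, CH2Cl2, 0 °C to rt; NaHCO3 wash; then K2CO3 (cat.), MeOH, rt
Reagents that add atoms: 3-chloroperoxybenzoic acid (mCPBA), OOC(=O)c1cccc(Cl)c1
Why: Baeyer–Villiger oxidation of an electron-rich benzaldehyde, in which the aryl group bearing a para methoxy substituent should migrate in preference to hydrogen to give formate 2, which methanol then transesterifies to the phenol.

Step 2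
Reactants: 3 3-bromo-4,5-dimethoxyphenol
Product: 4 5-(benzyloxy)-1-bromo-2,3-dimethoxybenzene
Conditions: BnBr, K2CO3, DMF, rt
Reagents that add atoms: benzyl bromide, BrCc1ccccc1
Why: Williamson ether synthesis on the phenoxide, placing on the future C5 oxygen a group that can later be removed without touching any methyl ether.

Step 3
Reactants: 4 5-(benzyloxy)-1-bromo-2,3-dimethoxybenzene
Product: 5 5-(benzyloxy)-2,3-dimethoxyphenol
Conditions: Pd2(dba)3 (cat.), t-BuXPhos (2-di-tert-butylphosphino-2',4',6'-triisopropylbiphenyl, cat.), KOH, 1,4-dioxane/H2O, 100 °C, degassed; then aq. HCl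
Reagents that add atoms: potassium hydroxide, [K+].[OH-]
Why: Palladium-catalysed hydroxylation of an aryl bromide (C–O cross-coupling with hydroxide), in which the bulky biaryl phosphine should drive C–O reductive elimination even from an electron-rich, ortho-substituted arylpalladium hydroxide.

Step 4
Reactants: 6 3,4,5-trimethoxybenzaldehyde
Product: 7 (E)-3-(3,4,5-trimethoxyphenyl)prop-2-enal
Conditions: Ph3P=CHCHO (1.1 equiv), toluene, 90 °C
Reagents that add atoms: (triphenylphosphoranylidene)acetaldehyde, O=CC=P(c1ccccc1)(c1ccccc1)c1ccccc1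
Why: Wittig olefination with a carbonyl-stabilized ylide, which should add the two-carbon enal unit with E geometry.

Step 5
Reactants: 5 5-(benzyloxy)-2,3-dimethoxyphenol; 7 (E)-3-(3,4,5-trimethoxyphenyl)prop-2-enal
Product: 10 5-(benzyloxy)-7,8-dimethoxy-2-(3,4,5-trimethoxyphenyl)-2H-chromene (racemic), via benzodioxaborin 8 (not isolated), via ortho-quinone methide 9 (not isolated)
Conditions: PhB(OH)2 (1.1 equiv), EtCO2H (cat.), toluene, reflux, Dean–Stark trap
Reagents that add atoms: none
Why: Phenylboronic acid esterifies the phenol of 5 and binds the aldehyde of 7, so that C-alkylation takes place inside a six-membered boron-tethered transition state at the ortho carbon and forms the C4–C4a bond of benzodioxaborin 8, which on heating with the acid expels phenylboronic anhydride to give the ortho-quinone methide 9, a 1-oxatriene. The closest known reaction type is the boronic acid-templated condensation of phenols with α,β-unsaturated aldehydes to 2H-chromenes. Ring C closes by thermal disrotatory oxa-6π electrocyclization of 9, which forms O1–C2 and restores the aromaticity of ring A. The new C2 stereocentre has no controlling element and is formed racemic, which is of no consequence because C2 becomes sp2 in step 7. The step needs ortho instead of para C-alkylation, secured by the boron tether, which reaches only C4a because the other ortho carbon (C8) bears a methoxy group. The Z geometry of the exocyclic alkene of 9 needed for closure should be favoured by the C5 benzyloxy group, which pushes the styryl arm toward the carbonyl oxygen.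

Step 6
Reactants: 10 5-(benzyloxy)-7,8-dimethoxy-2-(3,4,5-trimethoxyphenyl)-2H-chromene
Product: 11 rac-(2R,3S,4S)-5-(benzyloxy)-7,8-dimethoxy-2-(3,4,5-trimethoxyphenyl)chromane-3,4-diol (2,3-trans-3,4-cis)
Conditions: OsO4 (cat.), NMO, acetone/H2O, rt; Na2SO3 quench; crude diol carried on without acidic contact
Reagents that add atoms: osmium tetroxide (catalytic carrier of both oxygens), O=[Os](=O)(=O)=O; N-methylmorpholine N-oxide, C[N+]1([O-])CCOCC1; water, O
Why: Catalytic syn-dihydroxylation with OsO4/NMO of the cis-disubstituted styrene-type C3=C4 alkene, in which the osmium reagent should approach the face of ring C opposite to the C2 aryl group, so that both hydroxyls come out cis to each other and trans to the aryl group.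

Step 7
Reactants: 11 rac-(2R,3S,4S)-5-(benzyloxy)-7,8-dimethoxy-2-(3,4,5-trimethoxyphenyl)chromane-3,4-diol
Product: 14 5-(benzyloxy)-3-hydroxy-7,8-dimethoxy-2-(3,4,5-trimethoxyphenyl)-4H-chromen-4-one, via dihydroflavonol 12 (not isolated), via chromane-3,4-dione 13 (not isolated)
Conditions: IBX (2-iodoxybenzoic acid, 3.5 equiv), DMSO, rt to 45 °C
Reagents that add atoms: none
Why: IBX oxidation of a vicinal diol to the 1,2-dione without C–C cleavage (benzylic C4 carbinol first to 12, then the C3 carbinol to 13), after which the C2–H flanked by O1, the aryl group and the C3 ketone should enolize to the aromatic 3-hydroxy-4-pyranone, erasing all three stereocentres.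

Step 8
Reactants: 14 5-(benzyloxy)-3-hydroxy-7,8-dimethoxy-2-(3,4,5-trimethoxyphenyl)-4H-chromen-4-one
Product: 15 3,5-dihydroxy-7,8-dimethoxy-2-(3,4,5-trimethoxyphenyl)-4H-chromen-4-one (3,5-dihydroxy-7,8,3',4',5'-pentamethoxyflavone)
Conditions: H2 (1 atm), Pd/C, EtOAc/MeOH, rt
Reagents that add atoms: none
Why: Hydrogenolysis of the benzyl aryl ether on palladium, which should leave the five methyl ethers and the conjugated pyranone untouched and free the C5 hydroxyl.

**Compound list**

1 | 3-bromo-4,5-dimethoxybenzaldehyde | COc1cc(C=O)cc(Br)c1OC | starting material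
2 | 3-bromo-4,5-dimethoxyphenyl formate | COc1cc(OC=O)cc(Br)c1OC | intermediate (not isolated)
3 | 3-bromo-4,5-dimethoxyphenol | COc1cc(O)cc(Br)c1OC | intermediate
4 | 5-(benzyloxy)-1-bromo-2,3-dimethoxybenzene | COc1cc(OCc2ccccc2)cc(Br)c1OC | intermediate
5 | 5-(benzyloxy)-2,3-dimethoxyphenol | COc1cc(OCc2ccccc2)cc(O)c1OC | intermediate
6 | 3,4,5-trimethoxybenzaldehyde | COc1cc(C=O)cc(OC)c1OC | starting material
7 | (E)-3-(3,4,5-trimethoxyphenyl)prop-2-enal | COc1cc(/C=C/C=O)cc(OC)c1OC | intermediate
8 | 5-(benzyloxy)-7,8-dimethoxy-2-phenyl-4-[(E)-2-(3,4,5-trimethoxyphenyl)ethenyl]-4H-1,3,2-benzodioxaborinine (racemic) | COc1cc(OCc2ccccc2)c2c(c1OC)OB(c1ccccc1)O[C@@H]2/C=C/c1cc(OC)c(OC)c(OC)c1 | intermediate (not isolated)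
9 | (6Z)-5-(benzyloxy)-2,3-dimethoxy-6-[(2E)-3-(3,4,5-trimethoxyphenyl)prop-2-en-1-ylidene]cyclohexa-2,4-dien-1-one | COc1cc(/C=C/C=C2\C(=O)C(OC)=C(OC)C=C2OCc2ccccc2)cc(OC)c1OC | intermediate (not isolated)
10 | 5-(benzyloxy)-7,8-dimethoxy-2-(3,4,5-trimethoxyphenyl)-2H-chromene (racemic) | COc1cc(OCc2ccccc2)c2c(c1OC)O[C@H](c1cc(OC)c(OC)c(OC)c1)C=C2 | intermediate
11 | rac-(2R,3S,4S)-5-(benzyloxy)-7,8-dimethoxy-2-(3,4,5-trimethoxyphenyl)chromane-3,4-diol | COc1cc(OCc2ccccc2)c2c(c1OC)O[C@H](c1cc(OC)c(OC)c(OC)c1)[C@@H](O)[C@H]2O | intermediate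
12 | rac-(2R,3R)-5-(benzyloxy)-3-hydroxy-7,8-dimethoxy-2-(3,4,5-trimethoxyphenyl)chroman-4-one (2,3-trans-dihydroflavonol) | COc1cc(OCc2ccccc2)c2c(c1OC)O[C@H](c1cc(OC)c(OC)c(OC)c1)[C@@H](O)C2=O | intermediate (not isolated)
13 | 5-(benzyloxy)-7,8-dimethoxy-2-(3,4,5-trimethoxyphenyl)chromane-3,4-dione (racemic, labile at C2) | COc1cc(OCc2ccccc2)c2c(c1OC)O[C@H](c1cc(OC)c(OC)c(OC)c1)C(=O)C2=O | intermediate (not isolated)
14 | 5-(benzyloxy)-3-hydroxy-7,8-dimethoxy-2-(3,4,5-trimethoxyphenyl)-4H-chromen-4-one | COc1cc(OCc2ccccc2)c2c(c1OC)oc(-c1cc(OC)c(OC)c(OC)c1)c(O)c2=O | intermediate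
15 | 3,5-dihydroxy-7,8-dimethoxy-2-(3,4,5-trimethoxyphenyl)-4H-chromen-4-one | COc1cc(-c2oc3c(OC)c(OC)cc(O)c3c(=O)c2O)cc(OC)c1OC | target

**Step count**

Total: 8 steps. Longest linear sequence: 7 steps (steps 1, 2, 3, 5, 6, 7, 8 from compound 1).

**Steps most likely to fail**

1. Step 5. The ortho-quinone methide may be captured by a second molecule of the electron-rich phenol, or the flavene may oligomerize or disproportionate under the acid, faster than the electrocyclization delivers product. The benzodioxaborin may also resist fragmentation. The fallback sets out from phenol 5 and returns at chromene 10, forming the C4–C4a bond by a separate chelation-controlled step.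
   - Magnesium-mediated ortho-formylation (MgCl2, Et3N, paraformaldehyde, MeCN, reflux) should give 6-(benzyloxy)-2-hydroxy-3,4-dimethoxybenzaldehyde F1.
   - Claisen–Schmidt condensation of F1 with commercial 3,4,5-trimethoxyacetophenone (KOH, EtOH, rt) should give (E)-3-[6-(benzyloxy)-2-hydroxy-3,4-dimethoxyphenyl]-1-(3,4,5-trimethoxyphenyl)prop-2-en-1-one F2.
   - Luche reduction (NaBH4, CeCl3·7H2O, MeOH, 0 °C) should give the racemic (E)-3-[6-(benzyloxy)-2-hydroxy-3,4-dimethoxyphenyl]-1-(3,4,5-trimethoxyphenyl)prop-2-en-1-ol F3.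
   - A trace of acetic acid in warm toluene should ionize this doubly activated allylic alcohol; loss of the phenolic proton gives the same oxatriene 9, which closes to 10.

2. Step 7. The acid-labile diol may ionize at the C4 carbinol, the C3–C4 glycol may be cleaved, or the oxidation may stall at the hydroxy ketone. The fallback sets out from diol 11 and returns at flavonol 14 in two separate stages with different oxidants. DDQ in 1,4-dioxane at rt should dehydrogenate only the electron-rich benzylic C4 carbinol, giving dihydroflavonol 12, which is isolated here. I2 with KOAc in AcOH at 100 °C should then oxidize the derived enediol to 14. This fallback passes only through compounds of the list (F0).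

3. Step 4. The ylide may olefinate the product enal a second time (over-homologation to the dienal) while the electron-rich aldehyde reacts slowly. The fallback sets out from aldehyde 6 and returns at enal 7. Horner–Wadsworth–Emmons olefination (triethyl phosphonoacetate, NaH, THF, 0 °C to rt) should give ethyl (E)-3-(3,4,5-trimethoxyphenyl)prop-2-enoate F4. Reduction with i-Bu2AlH (CH2Cl2, −78 °C) should give (E)-3-(3,4,5-trimethoxyphenyl)prop-2-en-1-ol F5, and allylic oxidation with MnO2 (CH2Cl2, rt) should give 7.

**Further compounds**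

F1 | step 5 | 6-(benzyloxy)-2-hydroxy-3,4-dimethoxybenzaldehyde | COc1cc(OCc2ccccc2)c(C=O)c(O)c1OC
F2 | step 5 | (E)-3-[6-(benzyloxy)-2-hydroxy-3,4-dimethoxyphenyl]-1-(3,4,5-trimethoxyphenyl)prop-2-en-1-one | COc1cc(OCc2ccccc2)c(/C=C/C(=O)c2cc(OC)c(OC)c(OC)c2)c(O)c1OC
F3 | step 5 | (E)-3-[6-(benzyloxy)-2-hydroxy-3,4-dimethoxyphenyl]-1-(3,4,5-trimethoxyphenyl)prop-2-en-1-ol (racemic) | COc1cc(OCc2ccccc2)c(/C=C/[C@H](O)c2cc(OC)c(OC)c(OC)c2)c(O)c1OC
F0 | step 7 | none | none
F4 | step 4 | ethyl (E)-3-(3,4,5-trimethoxyphenyl)prop-2-enoate | CCOC(=O)/C=C/c1cc(OC)c(OC)c(OC)c1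
F5 | step 4 | (E)-3-(3,4,5-trimethoxyphenyl)prop-2-en-1-ol | OC/C=C/c1cc(OC)c(OC)c(OC)c1
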